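Readings and results were generated by integration for substances that don't exist; noise was put on by code.

A small charge, 0.0450 M of nucleophile against 0.050 M of electrophile, makes the nucleophile the limiting reagent in this flask. One nucleophile turns one electrophile into target, so I call the ratio c(nucleophile)/c(electrophile) the ceiling of the main step: 90.0%.

| setting | south-west | south-east | flask |
|---|---|---|---|
| electrophile | 0.025 M | 0.038 M | 0.050 M |
| nucleophile | 0.045 M | 0.045 M | 0.0450 M |
| buffer base | 0.10 M (fed, over 10 min) | 0.10 M (fed, over 10 min) | 0.100 M (fed, over 10 min) |
| buffer acid | 0.015 M | 0.015 M | 0.0150 M |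
| remark | run made earlier | run made earlier |  |
| time |  |  | 12 min |

| run | time / min | electrophile / % | target / % |
|---|---|---|---|
| south-west | 1.00 | 45.2 | 54.2 |
| south-west | 2.00 | 25.2 | 75.0 |
| south-west | 3.00 | 14.5 | 85.2 |
| south-west | 6.00 | 3.2 | 96.8 |
| south-west | 12.0 | 0 | 99.5 |
| south-east | 1.00 | 52.2 | 47.6 |
| south-east | 3.00 | 24.3 | 73.7 |
| south-east | 6.00 | 10.1 | 88.7 |
| south-east | 8.00 | 6.3 | 92.5 |
| south-east | 12.0 | 3.0 | 96.7 |

(readings scatter by 0.5 percentage points)

- acid is the free proton; pH is minus the decimal logarithm of its molar concentration
- percent here means electrophile units held: one side product counts as two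
- the numbers in the tables scatter by 0.5 percentage points (one standard deviation)
- on the list of suspects stand: buffer acid <-> buffer base + acid; protonated nucleophile <-> nucleophile + acid; electrophile + nucleophile -> acid + target + leaving group; electrophile + target -> side product
- the earlier runs do not show the pH; that part of a forecast is a guess

- part of the electrophile that has reacted at 12 min
- pH of the solution at 12 min

The ceiling is my first answer, and I put it back in. By its charges, the flask has an excess c(electrophile) − c(nucleophile) of 0.00500 M, and this excess enters the integrated second-order law. The south-west run has 14.5% electrophile left at 3.00 min. Through the integrated law, that reading gives a tail time, the reciprocal of rate constant times excess, of 9.33 min for this flask. Integrating over 12 min gives an estimate of 0.00165 M nucleophile remaining, so I commit to 86.7% reacted. The acid released should bring buffer acid to 0.0583 M and leave buffer base at 0.0567 M, but the runs show no pH.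

The forecast gives 87% (85% to 89.5%) and pH 7 (4.5 to 9.5), adding of the pH, “so the value is a guess”.

The flask gives 87.7% reacted and pH 6.69.

    buffer acid ⇌ buffer base + acid, settled at all times (K = 2.00 × 10⁻⁷ M)
    protonated nucleophile ⇌ nucleophile + acid, settled at all times (K = 4.00 × 10⁻⁶ M)
    electrophile + nucleophile → acid + target + leaving group (k = 0.440 M⁻¹ s⁻¹)
    electrophile + target → side product (k = 0.00230 M⁻¹ s⁻¹)

At 12 min the flask still holds 3.9% of its nucleophile, and the main step uses electrophile 7.9 times as fast as the side step. The reacted part of this flask stands 2.3 percentage points below the ceiling of 90.0%, with side product at 2.76%. A neighbour charged with 0.011 M nucleophile has a ceiling of 22.0%; at 12 min it has 0% of its nucleophile left and reads 23.3% reacted, with side product at 2.53%.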